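In chroman-2-one numbering, ring A (C4a, C5, C6, C7, C8, C8a) is a 4,6-dialkylresorcinol with unlike oxygens: O1 on C8a is acylated and the C7 oxygen is free. The plan therefore builds ring A last. It comes from an acyclic α-diazo enone that already holds the C4 stereocentre, ring B (catechol), ring C (dimethoxyphenyl) and the ester arm, and from a two-carbon silyl ynol ether. One light-driven cascade forges C5–C6, C6–C7, C8–C8a and C4a–C8a and sets the alkyl groups at C4a and C6. It hands over the C8a oxygen as a free phenol beside a silyl ether at C7. C4 comes from an earlier iridium-catalysed asymmetric allylic alkylation.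

Key step: step 12

Assumption: the (Sa,S,S) antipode of the phosphoramidite in step 4 is chosen by analogy with other aryl-substituted allylic carbonates; the sense of induction would be checked on 8, and the mirror-image ligand, equally available, used if needed.
Remark: the spatial arrangement at the stereocentre is the same from 7 to 29. Its descriptor is R in 7, S in 8, 14–16 and 22–25, and R in 26–29, only because the substituent ranking changes.

Step 1
Reactants: 1 3,4-bis(benzyloxy)benzaldehyde; 2 triethyl phosphonoacetate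
Product: 3 ethyl (E)-3-[3,4-bis(benzyloxy)phenyl]prop-2-enoate
Conditions: NaH, THF, 0 °C to rt
Reagents that add atoms: none
Why: Horner–Wadsworth–Emmons olefination of a non-enolisable aromatic aldehyde with a stabilised phosphonate anion reliably gives the E-cinnamate.

Step 2
Reactants: 3 ethyl cinnamate
Product: 4 (E)-3-[3,4-bis(benzyloxy)phenyl]prop-2-en-1-ol
Conditions: i-Bu2AlH (2.3 equiv), CH2Cl2, −78 to 0 °C; aq. potassium sodium tartrate
Reagents that add atoms: none
Why: 1,2-Reduction of an α,β-unsaturated ester with an aluminium hydride ends at the allylic alcohol and touches neither the alkene nor the benzyl ethers.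

Step 3
Reactants: 4 allylic alcohol
Product: 5 (E)-3-[3,4-bis(benzyloxy)phenyl]prop-2-en-1-yl methyl carbonate
Conditions: ClCO2Me, pyridine, CH2Cl2, 0 °C
Reagents that add atoms: methyl chloroformate COC(=O)Cl
Why: O-Acylation of a primary alcohol with a chloroformate installs a leaving group that releases its own base (methoxide) when it ionises in step 4.

Step 4
Reactants: 5 allylic carbonate; 6 dimethyl malonate
Product: 7 dimethyl 2-{(1R)-1-[3,4-bis(benzyloxy)phenyl]prop-2-en-1-yl}propanedioate
Conditions: [Ir(cod)Cl]2 (2 mol %), (Sa,S,S)-phosphoramidite from (S)-BINOL and bis[(S)-1-phenylethyl]amine (4 mol %), 1,5,7-triazabicyclo[4.4.0]dec-5-ene (8 mol %), THF, rt; then 5 and 6 (1.5 equiv), rt to 50 °C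
Reagents that add atoms: none
Why: In this iridium-catalysed asymmetric allylic alkylation the cyclometallated iridium–phosphoramidite complex ionises the carbonate, the liberated methoxide deprotonates 6, and the malonate attacks the aryl-bearing allyl terminus on the face away from the metal, so the chiral ligand fixes both the branched regiochemistry and the configuration of the new stereocentre (the future C4).

Step 5
Reactants: 7 allylated malonate
Product: 8 methyl (3S)-3-[3,4-bis(benzyloxy)phenyl]pent-4-enoate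
Conditions: NaCl, H2O, DMSO, 150 °C
Reagents that add atoms: none
Why: Krapcho dealkoxycarbonylation removes one ester under nearly neutral conditions, and the stereocentre, which lies β to the remaining ester, is not enolisable and keeps its arrangement.

Step 6
Reactants: 9 4-(3,4-dimethoxyphenyl)butanoic acid
Product: 11 4-(3,4-dimethoxyphenyl)-N-methoxy-N-methylbutanamide, via acyl imidazole 10 (not isolated)
Conditions: 1,1'-carbonyldiimidazole, CH2Cl2, rt; then MeNH(OMe)·HCl, rt
Reagents that add atoms: 1,1'-carbonyldiimidazole O=C(n1ccnc1)n1ccnc1; N,O-dimethylhydroxylamine hydrochloride CNOC.Cl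
Why: Amide coupling through the acyl imidazole avoids an acid chloride, which could close onto electron-rich ring C by Friedel–Crafts acylation.

Step 7
Reactants: 11 N-methoxy-N-methyl amide; 12 vinylmagnesium bromide
Product: 13 6-(3,4-dimethoxyphenyl)hex-1-en-3-one
Conditions: THF, −20 to 0 °C; inverse quench into cold 1 M HCl
Reagents that add atoms: none
Why: In the Weinreb ketone synthesis the amide accepts only one equivalent of the Grignard reagent, and quenching into cold acid keeps the released amine protonated so that it cannot add to the vinyl ketone.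

Step 8
Reactants: 8 pentenoate; 13 vinyl ketone
Product: 14 methyl (3S,4E)-3-[3,4-bis(benzyloxy)phenyl]-9-(3,4-dimethoxyphenyl)-6-oxonon-4-enoate
Conditions: second-generation Hoveyda–Grubbs catalyst (5 mol %), 1,4-benzoquinone (10 mol %), 13 (2 equiv), CH2Cl2, 40 °C
Reagents that add atoms: none
Why: Olefin cross-metathesis between a reactive terminal alkene and an electron-poor vinyl ketone that hardly homodimerises favours the E cross product, and benzoquinone suppresses ruthenium hydride-induced double-bond migration, which would erase the allylic stereocentre.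

Step 9
Reactants: 14 enone
Product: 16 methyl (3S,4E)-3-[3,4-bis(benzyloxy)phenyl]-7-diazo-9-(3,4-dimethoxyphenyl)-6-oxonon-4-enoate, via trifluoroacetyl diketone 15 (not isolated)
Conditions: LiN(SiMe3)2 (1.1 equiv), THF, −78 °C; CF3CO2CH2CF3, −78 °C; dilute HCl work-up; then 4-AcNHC6H4SO2N3, Et3N, H2O (1 equiv), MeCN, rt
Reagents that add atoms: 2,2,2-trifluoroethyl trifluoroacetate O=C(OCC(F)(F)F)C(F)(F)F; 4-acetamidobenzenesulfonyl azide CC(=O)Nc1ccc(cc1)S(=O)(=O)N=[N+]=[N-]
Why: In this detrifluoroacetylative (Regitz-type) diazo transfer, kinetic deprotonation at −78 °C takes the accessible α'-CH2 rather than the hindered γ-CH or the less acidic ester CH2, the diketone 15 is acidic enough for Et3N, and the adduct with the azide sheds the most electrophilic acyl group.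

Step 10
Reactants: 17 (trimethylsilyl)diazomethane; 18 carbon monoxide
Product: 20 triisopropyl{[(trimethylsilyl)ethynyl]oxy}silane, via lithium silylynolate 19 (not isolated)
Conditions: n-BuLi, THF, −78 °C; CO (1 atm), −78 °C; i-Pr3SiOSO2CF3, −78 to 0 °C
Reagents that add atoms: n-butyllithium [Li]CCCC; triisopropylsilyl trifluoromethanesulfonate CC(C)[Si](OS(=O)(=O)C(F)(F)F)(C(C)C)C(C)C
Why: Carbonylation of lithiated (trimethylsilyl)diazomethane gives an acyl anion that loses N2 to form the silyl ynolate, and the bulk of the C-silyl group and of the silyl triflate steers the silylation to oxygen.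

Step 11
Reactants: 20 C-silylated siloxyalkyne
Product: 21 (triisopropylsilyloxy)ethyne
Conditions: K2CO3 (20 mol %), MeOH, 0 °C; pentane extraction, kept cold as a solution
Reagents that add atoms: none
Why: Carbonate-catalysed protodesilylation of an alkynyl–SiMe3 bond is fast at 0 °C, whereas the hindered O–Si(i-Pr)3 bond resists methoxide.

Step 12
Reactants: 16 α-diazo enone; 21 (triisopropylsilyloxy)ethyne
Product: 26 methyl (3R)-3-[3,4-bis(benzyloxy)phenyl]-3-{5-[2-(3,4-dimethoxyphenyl)ethyl]-2-hydroxy-4-(triisopropylsilyloxy)phenyl}propanoate, via vinylketene 22 (not isolated), via alkenylcyclobutenone 23 (not isolated), via dienylketene 24 (not isolated), via cyclohexadienone 25 (not isolated)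
Conditions: 21 (2.5 equiv), degassed CH2Cl2 (0.05 M), hν (medium-pressure Hg lamp, Pyrex filter, λ > 300 nm), 15 °C; evaporate; toluene, 110 °C
Reagents that add atoms: none
Why: Direct excitation of 16 expels N2 while the alkenyl group moves to the diazo carbon (photochemical Wolff rearrangement, C5–C6); the electron-rich CH end of 21 then bonds to the central carbon of vinylketene 22 and the oxygen-bearing alkyne carbon to its α-carbon, a (2+2) cycloaddition that makes C8–C8a and C6–C7 and gives the 4-alkenylcyclobut-2-enone 23. On heating, 23 opens by conrotatory four-electron cleavage of its C6–C8a bond to dienylketene 24, ring A closes by disrotatory six-electron electrocyclisation (C4a–C8a) to cyclohexadienone 25, and tautomerisation gives phenol 26. The closest known reaction type is the Danheiser benzannulation in its diazo ketone variant with siloxyalkynes, which gives resorcinol monosilyl ethers; a diazo carbon bearing CH2 and a terminal siloxyalkyne are merely rarer partners within that class. No lasting stereocentre is formed, because the quaternary carbon of 23 and the sp3 C4a of 25 vanish on ring opening and aromatisation, and C4 is a bystander under these neutral conditions. The step needs regioselectivity, secured by the polarisation of the ynol ether (free OH ends on C8a, silyl ether on C7), and chemoselectivity for alkenyl migration over 1,2-hydride shift, favoured by unsensitised excitation of the s-Z conformer that the slim alkenyl and primary alkyl substituents allow. Light above 300 nm is absorbed by the diazo enone but not by the benzyl aryl ethers or rings B and C, and keeping the cold photochemical stage apart from the thermal stage means that no phenol is present while ketene is being generated.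

Step 13
Reactants: 26 phenol ester
Product: 28 (4R)-4-[3,4-bis(benzyloxy)phenyl]-6-[2-(3,4-dimethoxyphenyl)ethyl]-7-hydroxychroman-2-one, via silyl lactone 27 (not isolated)
Conditions: p-TsOH·H2O (10 mol %), toluene, 4 Å sieves, 80 °C; then 0 °C, THF, AcOH, n-Bu4NF
Reagents that add atoms: none
Why: Acid-catalysed lactonisation (intramolecular transesterification) uses the only hydroxyl that can reach the ester (on C8a), and acetic acid-buffered fluoride then cleaves the aryl silyl ether without opening the aryl ester or disturbing C4.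

Step 14
Reactants: 28 hydroxy lactone
Product: 29 (4R)-4-(3,4-dihydroxyphenyl)-6-[2-(3,4-dimethoxyphenyl)ethyl]-7-hydroxychroman-2-one (target)
Conditions: H2 (1 atm), Pd/C, EtOAc–THF, rt
Reagents that add atoms: none
Why: Catalytic hydrogenolysis cleaves the two benzyl ethers under neutral conditions in a non-nucleophilic solvent, while the lactone, the methyl ethers and the C4–aryl bonds (no benzylic C–O bond at C4) stay intact.

Compound list
1 | 3,4-bis(benzyloxy)benzaldehyde | O=Cc1ccc(OCc2ccccc2)c(OCc2ccccc2)c1 | starting material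
2 | triethyl phosphonoacetate | CCOC(=O)CP(=O)(OCC)OCC | starting material
3 | ethyl (E)-3-[3,4-bis(benzyloxy)phenyl]prop-2-enoate | CCOC(=O)/C=C/c1ccc(OCc2ccccc2)c(OCc2ccccc2)c1 | intermediate
4 | (E)-3-[3,4-bis(benzyloxy)phenyl]prop-2-en-1-ol | OC/C=C/c1ccc(OCc2ccccc2)c(OCc2ccccc2)c1 | intermediate
5 | (E)-3-[3,4-bis(benzyloxy)phenyl]prop-2-en-1-yl methyl carbonate | COC(=O)OC/C=C/c1ccc(OCc2ccccc2)c(OCc2ccccc2)c1 | intermediate
6 | dimethyl malonate | COC(=O)CC(=O)OC | starting material
7 | dimethyl 2-{(1R)-1-[3,4-bis(benzyloxy)phenyl]prop-2-en-1-yl}propanedioate | COC(=O)C(C(=O)OC)[C@@H](C=C)c1ccc(OCc2ccccc2)c(OCc2ccccc2)c1 | intermediate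
8 | methyl (3S)-3-[3,4-bis(benzyloxy)phenyl]pent-4-enoate | COC(=O)C[C@@H](C=C)c1ccc(OCc2ccccc2)c(OCc2ccccc2)c1 | intermediate
9 | 4-(3,4-dimethoxyphenyl)butanoic acid | OC(=O)CCCc1ccc(OC)c(OC)c1 | starting material
10 | 4-(3,4-dimethoxyphenyl)-1-(imidazol-1-yl)butan-1-one | O=C(CCCc1ccc(OC)c(OC)c1)n1ccnc1 | intermediate
11 | 4-(3,4-dimethoxyphenyl)-N-methoxy-N-methylbutanamide | CON(C)C(=O)CCCc1ccc(OC)c(OC)c1 | intermediate
12 | vinylmagnesium bromide | C=C[Mg]Br | starting material
13 | 6-(3,4-dimethoxyphenyl)hex-1-en-3-one | C=CC(=O)CCCc1ccc(OC)c(OC)c1 | intermediate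
14 | methyl (3S,4E)-3-[3,4-bis(benzyloxy)phenyl]-9-(3,4-dimethoxyphenyl)-6-oxonon-4-enoate | COC(=O)C[C@@H](/C=C/C(=O)CCCc1ccc(OC)c(OC)c1)c1ccc(OCc2ccccc2)c(OCc2ccccc2)c1 | intermediate
15 | methyl (3S,4E)-3-[3,4-bis(benzyloxy)phenyl]-7-[2-(3,4-dimethoxyphenyl)ethyl]-9,9,9-trifluoro-6,8-dioxonon-4-enoate (C7 epimers and enol forms) | COC(=O)C[C@@H](/C=C/C(=O)C(CCc1ccc(OC)c(OC)c1)C(=O)C(F)(F)F)c1ccc(OCc2ccccc2)c(OCc2ccccc2)c1 | intermediate
16 | methyl (3S,4E)-3-[3,4-bis(benzyloxy)phenyl]-7-diazo-9-(3,4-dimethoxyphenyl)-6-oxonon-4-enoate | COC(=O)C[C@@H](/C=C/C(=O)C(=[N+]=[N-])CCc1ccc(OC)c(OC)c1)c1ccc(OCc2ccccc2)c(OCc2ccccc2)c1 | intermediate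
17 | (trimethylsilyl)diazomethane | C[Si](C)(C)C=[N+]=[N-] | starting material
18 | carbon monoxide | [C-]#[O+] | starting material
19 | lithium 2-(trimethylsilyl)ethynolate | C[Si](C)(C)C#C[O-].[Li+] | intermediate
20 | triisopropyl{[(trimethylsilyl)ethynyl]oxy}silane | C[Si](C)(C)C#CO[Si](C(C)C)(C(C)C)C(C)C | intermediate
21 | (triisopropylsilyloxy)ethyne | C#CO[Si](C(C)C)(C(C)C)C(C)C | intermediate
22 | methyl (3S,4E)-3-[3,4-bis(benzyloxy)phenyl]-6-[2-(3,4-dimethoxyphenyl)ethyl]-7-oxohepta-4,6-dienoate (vinylketene) | COC(=O)C[C@@H](/C=C/C(=C=O)CCc1ccc(OC)c(OC)c1)c1ccc(OCc2ccccc2)c(OCc2ccccc2)c1 | intermediate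
23 | methyl (3S,4E)-3-[3,4-bis(benzyloxy)phenyl]-5-{1-[2-(3,4-dimethoxyphenyl)ethyl]-4-oxo-2-(triisopropylsilyloxy)cyclobut-2-en-1-yl}pent-4-enoate (both ring epimers) | COC(=O)C[C@@H](/C=C/C1(CCc2ccc(OC)c(OC)c2)C(=O)C=C1O[Si](C(C)C)(C(C)C)C(C)C)c1ccc(OCc2ccccc2)c(OCc2ccccc2)c1 | intermediate
24 | methyl (3S,4E,6E)-3-[3,4-bis(benzyloxy)phenyl]-6-[2-(3,4-dimethoxyphenyl)ethyl]-9-oxo-7-(triisopropylsilyloxy)nona-4,6,8-trienoate (dienylketene) | COC(=O)C[C@@H](/C=C/C(CCc1ccc(OC)c(OC)c1)=C(\C=C=O)O[Si](C(C)C)(C(C)C)C(C)C)c1ccc(OCc2ccccc2)c(OCc2ccccc2)c1 | intermediate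
25 | methyl (3S)-3-[3,4-bis(benzyloxy)phenyl]-3-{3-[2-(3,4-dimethoxyphenyl)ethyl]-6-oxo-4-(triisopropylsilyloxy)cyclohexa-2,4-dien-1-yl}propanoate (ring CH unassigned) | COC(=O)C[C@@H](C1C=C(CCc2ccc(OC)c(OC)c2)C(O[Si](C(C)C)(C(C)C)C(C)C)=CC1=O)c1ccc(OCc2ccccc2)c(OCc2ccccc2)c1 | intermediate
26 | methyl (3R)-3-[3,4-bis(benzyloxy)phenyl]-3-{5-[2-(3,4-dimethoxyphenyl)ethyl]-2-hydroxy-4-(triisopropylsilyloxy)phenyl}propanoate | COC(=O)C[C@@H](c1cc(CCc2ccc(OC)c(OC)c2)c(O[Si](C(C)C)(C(C)C)C(C)C)cc1O)c1ccc(OCc2ccccc2)c(OCc2ccccc2)c1 | intermediate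
27 | (4R)-4-[3,4-bis(benzyloxy)phenyl]-6-[2-(3,4-dimethoxyphenyl)ethyl]-7-(triisopropylsilyloxy)chroman-2-one | COc1ccc(CCc2cc3c(cc2O[Si](C(C)C)(C(C)C)C(C)C)OC(=O)C[C@@H]3c2ccc(OCc4ccccc4)c(OCc4ccccc4)c2)cc1OC | intermediate
28 | (4R)-4-[3,4-bis(benzyloxy)phenyl]-6-[2-(3,4-dimethoxyphenyl)ethyl]-7-hydroxychroman-2-one | COc1ccc(CCc2cc3c(cc2O)OC(=O)C[C@@H]3c2ccc(OCc4ccccc4)c(OCc4ccccc4)c2)cc1OC | intermediate
29 | (4R)-4-(3,4-dihydroxyphenyl)-6-[2-(3,4-dimethoxyphenyl)ethyl]-7-hydroxychroman-2-one | COc1ccc(CCc2cc3c(cc2O)OC(=O)C[C@@H]3c2ccc(O)c(O)c2)cc1OC | target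

Total step count: 14. Longest linear sequence: 10 (steps 1–5, 8, 9, 12, 13, 14).

Steps most likely to fail

**Step 12.**
- What may go wrong: a hydride may migrate from the CH2 next to the carbene centre in place of the alkenyl group. The enone may photoisomerise from E to Z, followed by a 1,5-hydrogen shift in the ketene. The cycloaddition of the disubstituted ketene may be too slow to outrun its dimerisation.
- Fallback (sets out from 3, comes back at 29): ring A is taken from a purchased arene and C4 is set by conjugate arylation.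
- 5-Bromo-2,4-dihydroxybenzaldehyde is benzylated (BnBr, K2CO3, DMF) to 2,4-bis(benzyloxy)-5-bromobenzaldehyde F1. Horner–Wadsworth–Emmons reaction with diethyl (3,4-dimethoxybenzyl)phosphonate (NaH, THF) gives the bromostilbene F2. Diimide (TsNHNH2, NaOAc, aq. THF, reflux) saturates the alkene without touching bromide or benzyl ethers and gives the bibenzyl bromide F3. Bromine–lithium exchange (n-BuLi, THF, −78 °C), B(Oi-Pr)3 and acidic work-up give the ring A boronic acid F4.
- Hayashi–Miyaura addition of F4 to 3 should give the diarylpropanoate F5. Conditions are [Rh(C2H4)2Cl]2, a chiral bicyclo[2.2.2]octa-2,5-diene ligand of the antipode that leads to the R product, KOH, dioxane–H2O, 50 °C.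
- Hydrogenolysis (H2, Pd/C, EtOAc) frees all four phenols to give the tetraphenol ester F6, and catalytic p-TsOH in warm THF–toluene closes the lactone to 29.

**Step 9.**
- What may go wrong: the base may abstract the doubly activated γ-CH (erosion of configuration, migration of the double bond) or the ester CH2 instead of the α'-CH2. C-Acylation of the enolate may also be incomplete.
- Fallback (sets out from 8, comes back at 22 and hence 26): the same vinylketene is reached without a diazo compound, by dehydrochlorination of an acid chloride.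
- The lithium dienediolate of crotonic acid (2 equiv LiN(i-Pr)2, THF) is alkylated at its α-carbon with 4-(2-bromoethyl)-1,2-dimethoxybenzene to give 2-[2-(3,4-dimethoxyphenyl)ethyl]but-3-enoic acid F7.
- Cross-metathesis of 8 with F7 (second-generation Hoveyda–Grubbs catalyst, CH2Cl2, 40 °C) gives the β,γ-unsaturated acid F8. Its α-epimers are of no consequence.
- (COCl)2 with catalytic DMF gives the acid chloride F9. Slow addition of F9 to Et3N and 21 in toluene generates 22, which is trapped as 23 and heated on to 26 as in step 12.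

**Step 11.**
- What may go wrong: methoxide may attack the oxygen-bound silicon instead of the carbon-bound one. The silyl group of the terminal ynol ether may migrate from oxygen to carbon on concentration. The volatile product may be lost.
- Fallback (sets out from 16, comes back at 28): the silyl ynol ether is replaced by an alkyl ynol ether whose alkyl group leaves under the acid of step 13.
- tert-Butanol, KH and trichloroethylene (THF, −50 °C to rt) give (E)-1-tert-butoxy-1,2-dichloroethene F10. n-BuLi (2.2 equiv, −78 to −40 °C) and a methanol quench give tert-butoxyethyne F11, kept cold as a solution.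
- Irradiation of 16 with F11 under the conditions of step 12 gives the tert-butoxy alkenylcyclobutenone F12. Excess F11 is pumped off before heating, which then leads to the tert-butyl ether phenol F13.
- Catalytic p-TsOH in toluene at 80 °C expels 2-methylpropene and methanol and gives 28 directly, so the fluoride treatment is no longer needed.

Further compounds
F1 | step 12 | 2,4-bis(benzyloxy)-5-bromobenzaldehyde | O=Cc1cc(Br)c(OCc2ccccc2)cc1OCc1ccccc1
F2 | step 12 | bromostilbene, (E)-1,5-bis(benzyloxy)-2-bromo-4-[2-(3,4-dimethoxyphenyl)ethenyl]benzene | COc1ccc(/C=C/c2cc(Br)c(OCc3ccccc3)cc2OCc2ccccc2)cc1OC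
F3 | step 12 | bibenzyl bromide, 1,5-bis(benzyloxy)-2-bromo-4-[2-(3,4-dimethoxyphenyl)ethyl]benzene | COc1ccc(CCc2cc(Br)c(OCc3ccccc3)cc2OCc2ccccc2)cc1OC
F4 | step 12 | ring A boronic acid, {2,4-bis(benzyloxy)-5-[2-(3,4-dimethoxyphenyl)ethyl]phenyl}boronic acid | COc1ccc(CCc2cc(B(O)O)c(OCc3ccccc3)cc2OCc2ccccc2)cc1OC
F5 | step 12 | diarylpropanoate, ethyl (3R)-3-{2,4-bis(benzyloxy)-5-[2-(3,4-dimethoxyphenyl)ethyl]phenyl}-3-[3,4-bis(benzyloxy)phenyl]propanoate | CCOC(=O)C[C@@H](c1cc(CCc2ccc(OC)c(OC)c2)c(OCc2ccccc2)cc1OCc1ccccc1)c1ccc(OCc2ccccc2)c(OCc2ccccc2)c1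
F6 | step 12 | tetraphenol ester, ethyl (3R)-3-{2,4-dihydroxy-5-[2-(3,4-dimethoxyphenyl)ethyl]phenyl}-3-(3,4-dihydroxyphenyl)propanoate | CCOC(=O)C[C@@H](c1cc(CCc2ccc(OC)c(OC)c2)c(O)cc1O)c1ccc(O)c(O)c1
F7 | step 9 | 2-[2-(3,4-dimethoxyphenyl)ethyl]but-3-enoic acid | C=CC(CCc1ccc(OC)c(OC)c1)C(=O)O
F8 | step 9 | β,γ-unsaturated acid, (3E,5S)-5-[3,4-bis(benzyloxy)phenyl]-2-[2-(3,4-dimethoxyphenyl)ethyl]-7-methoxy-7-oxohept-3-enoic acid | COC(=O)C[C@@H](/C=C/C(CCc1ccc(OC)c(OC)c1)C(=O)O)c1ccc(OCc2ccccc2)c(OCc2ccccc2)c1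
F9 | step 9 | acid chloride, methyl (3S,4E)-3-[3,4-bis(benzyloxy)phenyl]-6-(chlorocarbonyl)-8-(3,4-dimethoxyphenyl)oct-4-enoate | COC(=O)C[C@@H](/C=C/C(CCc1ccc(OC)c(OC)c1)C(=O)Cl)c1ccc(OCc2ccccc2)c(OCc2ccccc2)c1
F10 | step 11 | (E)-1-tert-butoxy-1,2-dichloroethene | CC(C)(C)O/C(Cl)=C\Cl
F11 | step 11 | tert-butoxyethyne | C#COC(C)(C)C
F12 | step 11 | tert-butoxy alkenylcyclobutenone, methyl (3S,4E)-3-[3,4-bis(benzyloxy)phenyl]-5-{2-tert-butoxy-1-[2-(3,4-dimethoxyphenyl)ethyl]-4-oxocyclobut-2-en-1-yl}pent-4-enoate | COC(=O)C[C@@H](/C=C/C1(CCc2ccc(OC)c(OC)c2)C(=O)C=C1OC(C)(C)C)c1ccc(OCc2ccccc2)c(OCc2ccccc2)c1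
F13 | step 11 | tert-butyl ether phenol, methyl (3R)-3-[3,4-bis(benzyloxy)phenyl]-3-{4-tert-butoxy-5-[2-(3,4-dimethoxyphenyl)ethyl]-2-hydroxyphenyl}propanoate | COC(=O)C[C@@H](c1cc(CCc2ccc(OC)c(OC)c2)c(OC(C)(C)C)cc1O)c1ccc(OCc2ccccc2)c(OCc2ccccc2)c1
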